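**Plan**

- Retrosynthesis: the C9 carbinol is traced back to an N-acyl oxazolidinone carbonyl. The C7–C8 bond is then cut to an aryloxyacetyl imide enolate and 3,4,5-trimethoxybenzyl bromide. Last, the N–acyl bond and the ArO–CH2 bond are cut to the auxiliary, bromoacetic acid and methoxyeugenol.
- Enabling feature: C8 carries the ether oxygen of the 4-allyl-2,6-dimethoxyphenyl ring and lies between C7 (the CH2 on the 3,4,5-trimethoxyphenyl ring) and C9 (CH2OH). With C9 at the carboxyl level, C8 is the α-carbon of an aryloxyacetic acid and can be benzylated as an enolate.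
- Forward order: no ring is formed, since both benzene rings are purchased. The chain is joined O–C8 first (phenol carboxymethylation), then N–C9 (auxiliary loading), then C7–C8 (enolate benzylation), and C9 is reduced last.
- Stereochemistry: the only stereocentre, (R)-C8, is set in the benzylation by the (S)-4-benzyl group of the oxazolidinone acting on the sodium-chelated Z-enolate. The final reduction does not touch it.

Key step: step 3

Remark: C7/C8/C9 denote the benzylic CH2, the O-bearing methine and the CH2OH carbon of the trimethoxyphenylpropane unit. The stereocentre written O[C@@H](CO)C… in the target is (R) (OAr > CH2OH > CH2Ar > H). Compounds 1, 2, 4 and 7 are taken to be commercial.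

**Route**

Step 1
Reactants: 1 4-allyl-2,6-dimethoxyphenol (methoxyeugenol); 2 bromoacetic acid
Product: 3 2-(4-allyl-2,6-dimethoxyphenoxy)acetic acid
Conditions: NaOH (aq, 2.5 equiv), N2, 80–90 °C; then aq HCl to pH 1
Reagents that add atoms: none
Why: Williamson ether synthesis in which the sodium phenoxide displaces bromide from sodium bromoacetate (SN2 at a primary α-halo carboxylate), the classical preparation of aryloxyacetic acids; the allyl group should not migrate into conjugation in aqueous hydroxide at this temperature, and no stereocentre is involved.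

Step 2
Reactants: 3 2-(4-allyl-2,6-dimethoxyphenoxy)acetic acid; 4 (S)-4-benzyloxazolidin-2-one
Product: 6 (S)-4-benzyl-3-[2-(4-allyl-2,6-dimethoxyphenoxy)acetyl]oxazolidin-2-one, via pivalic mixed anhydride 5 (not isolated)
Conditions: PivCl (1.1 equiv), Et3N (2.5 equiv), THF, −20 °C; then LiCl (1.2 equiv), 4 (1.0 equiv), −20 °C → rt
Reagents that add atoms: none
Why: N-acylation of an oxazolidinone through a mixed pivalic anhydride (Et3N/LiCl variant), in which the tert-butyl group shields the pivaloyl carbonyl so that the lithium-coordinated oxazolidinone should attack the aryloxyacetyl carbonyl; the auxiliary stereocentre is not involved.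

Step 3
Reactants: 6 (S)-4-benzyl-3-[2-(4-allyl-2,6-dimethoxyphenoxy)acetyl]oxazolidin-2-one; 7 3,4,5-trimethoxybenzyl bromide
Product: 9 (S)-4-benzyl-3-[(R)-2-(4-allyl-2,6-dimethoxyphenoxy)-3-(3,4,5-trimethoxyphenyl)propanoyl]oxazolidin-2-one, via sodium Z-enolate 8 (not isolated)
Conditions: NaHMDS (1.15 equiv), THF, −78 °C, 45 min; then 7 (3 equiv, in THF), −78 → −45 °C; AcOH/THF quench at −45 °C
Reagents that add atoms: none
Why: NaHMDS removes the imide α-proton, which is far more acidic than the allylic/benzylic CH2 of the allyl side chain, to give the sodium-chelated Z-enolate 8 (Na+ bridging the enolate oxygen and the ring carbonyl, aryloxy group cis to the enolate oxygen), whose α-carbon then displaces bromide from 7 in an SN2 step that forms the C7–C8 bond. The closest known reaction type is the Evans alkylation of alkoxy- and aryloxyacetyl (glycolate) oxazolidinone imides with allylic and benzylic halides. No ring is closed. The new stereocentre C8 is controlled by the C4 benzyl group of the auxiliary, which shields one face of the rigid chelate so that the electrophile enters from the other; with the (S)-auxiliary this should give (R)-C8, the same facial sense as in propionate and glycolate alkylations. The step needs C- over O-alkylation, mono-alkylation and high facial selectivity: the soft benzylic bromide and the tight sodium chelate favour C-attack, A(1,3) strain disfavours re-enolisation of the product, and the fixed Z-geometry secures the facial bias, the two ortho-methoxy groups being remote from the reacting carbon.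

Step 4
Reactants: 9 (S)-4-benzyl-3-[(R)-2-(4-allyl-2,6-dimethoxyphenoxy)-3-(3,4,5-trimethoxyphenyl)propanoyl]oxazolidin-2-one
Product: 10 (R)-2-(4-allyl-2,6-dimethoxyphenoxy)-3-(3,4,5-trimethoxyphenyl)propan-1-ol (CNP0175911.1)
Conditions: LiBH4 (2 equiv), MeOH (2 equiv), THF, 0 °C; aq NaOH work-up
Reagents that add atoms: none
Why: Reductive cleavage of an N-acyl oxazolidinone with LiBH4/MeOH, in which hydride adds to the more electrophilic exocyclic carbonyl and the resulting aldehyde is reduced on to the primary alcohol with release of the auxiliary; C8 is not enolised under these cold, weakly basic conditions and should keep its (R) configuration, and the terminal alkene and aryl ethers are inert to borohydride.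

**Compound list**

1 | 4-allyl-2,6-dimethoxyphenol (methoxyeugenol) | C=CCc1cc(OC)c(O)c(OC)c1 | starting material
2 | bromoacetic acid | OC(=O)CBr | starting material
3 | 2-(4-allyl-2,6-dimethoxyphenoxy)acetic acid | C=CCc1cc(OC)c(OCC(=O)O)c(OC)c1 | intermediate
4 | (S)-4-benzyloxazolidin-2-one | O=C1OC[C@H](Cc2ccccc2)N1 | starting material
5 | 2-(4-allyl-2,6-dimethoxyphenoxy)acetic pivalic anhydride | C=CCc1cc(OC)c(OCC(=O)OC(=O)C(C)(C)C)c(OC)c1 | intermediate
6 | (S)-4-benzyl-3-[2-(4-allyl-2,6-dimethoxyphenoxy)acetyl]oxazolidin-2-one | C=CCc1cc(OC)c(OCC(=O)N2C(=O)OC[C@@H]2Cc3ccccc3)c(OC)c1 | intermediate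
7 | 3,4,5-trimethoxybenzyl bromide | BrCc1cc(OC)c(OC)c(OC)c1 | starting material
8 | sodium (Z)-2-(4-allyl-2,6-dimethoxyphenoxy)-1-[(S)-4-benzyl-2-oxooxazolidin-3-yl]ethen-1-olate (sodium Z-enolate of 6) | C=CCc1cc(OC)c(O/C=C(\[O-])N2C(=O)OC[C@@H]2Cc3ccccc3)c(OC)c1.[Na+] | intermediate
9 | (S)-4-benzyl-3-[(R)-2-(4-allyl-2,6-dimethoxyphenoxy)-3-(3,4,5-trimethoxyphenyl)propanoyl]oxazolidin-2-one | C=CCc1cc(OC)c(O[C@@H](C(=O)N2C(=O)OC[C@@H]2Cc3ccccc3)Cc4cc(OC)c(OC)c(OC)c4)c(OC)c1 | intermediate
10 | (R)-2-(4-allyl-2,6-dimethoxyphenoxy)-3-(3,4,5-trimethoxyphenyl)propan-1-ol | C=CCc1cc(OC)c(O[C@@H](CO)Cc2cc(OC)c(OC)c(OC)c2)c(OC)c1 | target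

**Step count and risks**

Total step count: 4. Longest linear sequence: 4 steps (1 → 3 → 6 → 9 → 10).

Steps most likely to fail:

1. Step 3. The benzylic bromide may react too slowly at the temperatures the sodium enolate tolerates. On warming, the enolate may fragment by loss of the oxazolidinone anion, or the chelate may loosen and facial selectivity erode. The fallback builds the C8–O bond with inversion instead of the C7–C8 bond; it sets out from phenol 1 and rejoins the route at target 10. Commercial 3,4,5-trimethoxyphenylmagnesium bromide should open commercial (S)-tert-butyldimethylsilyl glycidyl ether at its terminal carbon (CuI cat., THF, −30 °C) to give (S)-1-[(tert-butyldimethylsilyl)oxy]-3-(3,4,5-trimethoxyphenyl)propan-2-ol F1. A Mitsunobu reaction of F1 with 1 (PPh3, DIAD, toluene, 0 °C → rt) should invert the carbinol centre and give tert-butyl{[(R)-2-(4-allyl-2,6-dimethoxyphenoxy)-3-(3,4,5-trimethoxyphenyl)propyl]oxy}dimethylsilane F2. TBAF in THF should then release 10.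

2. Step 2. Acyl transfer from the mixed anhydride may go astray, either by attack at the pivaloyl carbonyl or by base-induced ketene formation from the activated aryloxyacetyl unit. The fallback reverses the order of bond formation and also bypasses acid 3; it sets out from oxazolidinone 4 and rejoins at imide 6. Deprotonation of 4 with n-BuLi (THF, −78 °C) gives lithium (S)-4-benzyl-2-oxooxazolidin-3-ide F3, which is acylated with bromoacetyl bromide to (S)-4-benzyl-3-(2-bromoacetyl)oxazolidin-2-one F4. O-alkylation of phenol 1 with F4 (K2CO3, acetone, rt) should then give 6.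

3. Step 4. Hydride may attack the ring carbamate carbonyl of the hindered α-branched imide (endocyclic cleavage), opening the auxiliary instead of releasing the alcohol. The fallback sets out from 9 and rejoins at 10. Hydrolysis with LiOH/H2O2 (THF–H2O, 0 °C; Na2SO3 quench), which is selective for the exocyclic carbonyl, should give (R)-2-(4-allyl-2,6-dimethoxyphenoxy)-3-(3,4,5-trimethoxyphenyl)propanoic acid F5. Reduction of F5 with LiAlH4 (THF, 0 °C), which leaves the isolated alkene alone, should give 10.

**Further compounds**

F1 | step 3 | (S)-1-[(tert-butyldimethylsilyl)oxy]-3-(3,4,5-trimethoxyphenyl)propan-2-ol | CC(C)(C)[Si](C)(C)OC[C@@H](O)Cc1cc(OC)c(OC)c(OC)c1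
F2 | step 3 | tert-butyl{[(R)-2-(4-allyl-2,6-dimethoxyphenoxy)-3-(3,4,5-trimethoxyphenyl)propyl]oxy}dimethylsilane | C=CCc1cc(OC)c(O[C@@H](CO[Si](C)(C)C(C)(C)C)Cc2cc(OC)c(OC)c(OC)c2)c(OC)c1
F3 | step 2 | lithium (S)-4-benzyl-2-oxooxazolidin-3-ide | O=C1OC[C@H](Cc2ccccc2)[N-]1.[Li+]
F4 | step 2 | (S)-4-benzyl-3-(2-bromoacetyl)oxazolidin-2-one | O=C(CBr)N1C(=O)OC[C@@H]1Cc2ccccc2
F5 | step 4 | (R)-2-(4-allyl-2,6-dimethoxyphenoxy)-3-(3,4,5-trimethoxyphenyl)propanoic acid | C=CCc1cc(OC)c(O[C@@H](C(=O)O)Cc2cc(OC)c(OC)c(OC)c2)c(OC)c1
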